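**Plan**
- Retrosynthetic cuts, in this order: the O–tert-butyl bond of a protected 4'-OH, the O5'–acyl ester bond, the C1'–C(=O) bond to the cinnamoyl unit, the ring bond C5'–C6' of ring A, and last the C2'–C(alkyne) bond between a squarate and methoxyethyne.
- Enabling feature: in ring A the five carbons C2'–C6' all bear oxygen and C2'/C5' are para, so ring A is a masked 1,4-benzoquinone. C2'–C5' with their four oxygens are the four ring carbons of a squarate; C1' and C6' are the two carbons of methoxyethyne.
- Forward: dimethyl squarate → methyl tert-butyl squarate → methoxyacetylide adduct → thermal ring expansion builds ring A (the only ring made) as a fully differentiated trialkoxyquinone → photoacylation of its single C–H with trans-cinnamaldehyde attaches the enone and ring B → esterification at O5' → acid removal of the tert-butyl group.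
- Stereochemistry: the one stereocentre is bought as (S)-2-methylbutanoic acid and attached without touching it; the E-alkene comes from trans-cinnamaldehyde.

Key step: step 5

Remark: ring A is numbered as in a chalcone (C1' carries the cinnamoyl group); the regiochemistry of step 4 is assumed to follow the steric and electronic bias given there and would be confirmed on 10 by HMBC before the route continues.

**Step 1**
Reactants: 1 dimethyl squarate (3,4-dimethoxycyclobut-3-ene-1,2-dione)
Product: 3 3-hydroxy-4-methoxycyclobut-3-ene-1,2-dione, via sodium methyl squarate 2 (not isolated)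
Conditions: NaOH (1.0 equiv), H2O/THF, 0 °C; then 1 M HCl (1.0 equiv), evaporate, extract the residue with acetone
Reagents that add atoms: sodium hydroxide, [Na+].[OH-]
Why: Saponification of a vinylogous ester (addition–elimination of hydroxide at the alkoxy-bearing ring carbon) should stop at the half ester because the delocalised monoanion 2 is no longer electrophilic towards a second equivalent of hydroxide.

**Step 2**
Reactants: 3 3-hydroxy-4-methoxycyclobut-3-ene-1,2-dione
Product: 5 3-tert-butoxy-4-methoxycyclobut-3-ene-1,2-dione, via silver methyl squarate 4 (not isolated)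
Conditions: Ag2O (0.55 equiv), 4 Å MS, Et2O/CH2Cl2, rt, dark; then t-BuCl (5 equiv), rt, dark
Reagents that add atoms: tert-butyl chloride, CC(C)(C)Cl
Why: Silver-assisted SN1-type O-alkylation of the squarate (vinylogous carboxylate) anion by tert-butyl chloride, the way di-tert-butyl squarate is made from silver squarate, should place the tert-butyl group on the enolate oxygen and give the 1,2-dione diester, driven by precipitation of silver chloride.

**Step 3**
Reactants: 6 chloroacetaldehyde dimethyl acetal (2-chloro-1,1-dimethoxyethane)
Product: 8 methoxyacetylene (methoxyethyne), via sodium methoxyacetylide 7 (not isolated)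
Conditions: NaNH2 (3 equiv), liq. NH3, −33 °C; evaporate NH3; cold sat. aq NaCl; distil the low-boiling alkyne into a cold trap, take up in dry THF
Reagents that add atoms: none
Why: Double dehydro-elimination with sodium amide (E2 loss of methanol to the chloro enol ether, then of hydrogen chloride) is the classical preparation of alkoxyacetylenes from chloroacetals, and the acetylide salt 7 formed by the third equivalent of base shields the ynol ether until the aqueous quench.

**Step 4**
Reactants: 5 3-tert-butoxy-4-methoxycyclobut-3-ene-1,2-dione; 8 methoxyacetylene
Product: 10 (±)-2-tert-butoxy-4-hydroxy-3-methoxy-4-(methoxyethynyl)cyclobut-2-en-1-one, via lithium methoxyacetylide 9 (not isolated)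
Conditions: 8, n-BuLi (1.05 equiv), THF, −78 °C; cannulate into 5, THF, −78 °C; sat. aq NH4Cl at −78 °C; short filtration through neutralised silica
Reagents that add atoms: none
Why: 1,2-Addition of a lithium acetylide to a squarate carbonyl at −78 °C is the standard entry to 4-alkynyl-4-hydroxycyclobutenones, and attack should go to the carbonyl flanked by the methoxy-bearing carbon because the tert-butyl group screens the carbonyl next to it and because the hindered, twisted tert-butoxy oxygen is the weaker π-donor and so leaves the carbonyl vinylogous to it the more electrophilic; the new carbinol centre is formed racemic and disappears in step 5.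

**Step 5**
Reactants: 10 (±)-2-tert-butoxy-4-hydroxy-3-methoxy-4-(methoxyethynyl)cyclobut-2-en-1-one
Product: 13 3-tert-butoxy-2,5-dimethoxy-1,4-benzoquinone, via enynyl ketene 11 (not isolated), via ring-closed diradical 12 (not isolated)
Conditions: degassed toluene (0.02 M), 80 °C (raise to 110 °C if slow)
Reagents that add atoms: none
Why: Heating opens the C1–C4 bond of the cyclobutenone in a thermal conrotatory 4π electrocyclic reaction in which the hydroxyl group, the better donor on C4, turns outward and the alkynyl group inward, so that the (Z)-enynyl ketene 11 has ketene and alkyne on the same side. The ketene carbon (future C5') then bonds to the distal, methoxy-bearing alkyne carbon (future C6') in a 6-endo closure that makes ring A as the aromatic diradical 12 (phenoxyl oxygen on C5', σ-radical on C1'), and transfer of the hydroxyl hydrogen from O2' to C1', directly or relayed by the medium, gives quinone 13. This is the Moore rearrangement of 4-alkynyl-4-hydroxycyclobutenones (the enyne–ketene counterpart of the Myers–Saito cyclisation), established for the acetylide adducts of dialkyl squarates. No stereocentre is created, and the racemic carbinol centre of 10 becomes the C2' carbonyl carbon. The selectivity needed is six- over five-membered closure (quinone rather than alkylidenecyclopentenedione), and an electron-donating alkoxy group on the alkyne, like alkyl and unlike aryl, silyl or ester groups, should steer closure to the six-membered ring; having no β-hydrogen, the methoxy group also cannot be lost by retro-ene fragmentation at this temperature. The position of every oxygen in 13 (carbonyls at C2' and C5', methoxy at C3' and C6', tert-butoxy at C4', hydrogen at C1') follows directly from the constitution of 10.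

**Step 6**
Reactants: 13 3-tert-butoxy-2,5-dimethoxy-1,4-benzoquinone; 14 trans-cinnamaldehyde
Product: 15 (E)-1-(4-tert-butoxy-2,5-dihydroxy-3,6-dimethoxyphenyl)-3-phenylprop-2-en-1-one
Conditions: hν (420–450 nm LEDs or sunlamp through Pyrex), 14 (5 equiv), degassed PhH, 20 °C
Reagents that add atoms: none
Why: Photo-Friedel–Crafts acylation of a quinone by an aldehyde (hydrogen abstraction from the formyl group by the excited quinone, bonding of the acyl radical to a ring carbon, tautomerisation) can acylate only the one unsubstituted ring carbon C1' and delivers the chelated 2'-OH and the free 5'-OH in the same event, with the E-alkene carried over from 14 and, should some Z-isomer arise by sensitisation, restored by a trace of iodine.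

**Step 7**
Reactants: 15 (E)-1-(4-tert-butoxy-2,5-dihydroxy-3,6-dimethoxyphenyl)-3-phenylprop-2-en-1-one; 16 (S)-2-methylbutanoic acid
Product: 17 2-tert-butoxy-4-hydroxy-3,6-dimethoxy-5-[(E)-3-phenylprop-2-enoyl]phenyl (2S)-2-methylbutanoate
Conditions: DCC (1.2 equiv), DMAP (0.1 equiv), CH2Cl2, 0 °C → rt
Reagents that add atoms: none
Why: Steglich esterification should acylate the free 5'-OH in preference to the 2'-OH, which is hydrogen-bonded to the ketone and the weaker nucleophile, and the weakly basic carbodiimide/DMAP conditions at 0 °C should leave the α-stereocentre of the acyl group untouched so that the (S)-configuration of 16 is carried into 17.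

**Step 8**
Reactants: 17 2-tert-butoxy-4-hydroxy-3,6-dimethoxy-5-[(E)-3-phenylprop-2-enoyl]phenyl (2S)-2-methylbutanoate
Product: 18 2,4-dihydroxy-3,6-dimethoxy-5-[(E)-3-phenylprop-2-enoyl]phenyl (2S)-2-methylbutanoate (CNP0237988.1)
Conditions: TFA/CH2Cl2 (1:4), 0 °C, short exposure; evaporate with toluene, no basic wash; chromatography on silica
Reagents that add atoms: none
Why: Acidolysis of an aryl tert-butyl ether (E1 loss of the tert-butyl cation as isobutene) unmasks the 4'-OH, while the aryl ester, the enone and both methyl ethers are stable to cold anhydrous trifluoroacetic acid, and the base-free work-up avoids acyl migration from O5' to the neighbouring O4'.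

**Compound list**
1 | dimethyl squarate (3,4-dimethoxycyclobut-3-ene-1,2-dione) | COC1=C(OC)C(=O)C1=O | starting material
2 | sodium 2-methoxy-3,4-dioxocyclobut-1-en-1-olate (sodium methyl squarate) | COC1=C([O-])C(=O)C1=O.[Na+] | intermediate (not isolated)
3 | 3-hydroxy-4-methoxycyclobut-3-ene-1,2-dione (methyl hydrogen squarate) | COC1=C(O)C(=O)C1=O | intermediate
4 | silver(I) 2-methoxy-3,4-dioxocyclobut-1-en-1-olate (silver methyl squarate) | COC1=C([O-])C(=O)C1=O.[Ag+] | intermediate (not isolated)
5 | 3-tert-butoxy-4-methoxycyclobut-3-ene-1,2-dione (methyl tert-butyl squarate) | COC1=C(OC(C)(C)C)C(=O)C1=O | intermediate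
6 | chloroacetaldehyde dimethyl acetal (2-chloro-1,1-dimethoxyethane) | COC(CCl)OC | starting material
7 | sodium methoxyacetylide | COC#[C-].[Na+] | intermediate (not isolated)
8 | methoxyacetylene (methoxyethyne) | COC#C | intermediate
9 | lithium methoxyacetylide | COC#[C-].[Li+] | intermediate (not isolated)
10 | (±)-2-tert-butoxy-4-hydroxy-3-methoxy-4-(methoxyethynyl)cyclobut-2-en-1-one | O=C1C(OC(C)(C)C)=C(OC)C1(O)C#COC | intermediate
11 | (3Z)-2-tert-butoxy-4-hydroxy-3,6-dimethoxyhexa-1,3-dien-5-yn-1-one (enynyl ketene) | O=C=C(OC(C)(C)C)/C(OC)=C(/O)C#COC | intermediate (not isolated)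
12 | 2-tert-butoxy-4-hydroxy-3,6-dimethoxy-5-dehydrophenoxyl (ring-closed diradical) | [O]c1c(OC(C)(C)C)c(OC)c(O)[c]c1OC | intermediate (not isolated)
13 | 3-tert-butoxy-2,5-dimethoxy-1,4-benzoquinone | COC1=CC(=O)C(OC)=C(OC(C)(C)C)C1=O | intermediate
14 | trans-cinnamaldehyde | O=C/C=C/c1ccccc1 | starting material
15 | (E)-1-(4-tert-butoxy-2,5-dihydroxy-3,6-dimethoxyphenyl)-3-phenylprop-2-en-1-one | O=C(/C=C/c1ccccc1)c1c(O)c(OC)c(OC(C)(C)C)c(O)c1OC | intermediate
16 | (S)-2-methylbutanoic acid | CC[C@H](C)C(=O)O | starting material
17 | 2-tert-butoxy-4-hydroxy-3,6-dimethoxy-5-[(E)-3-phenylprop-2-enoyl]phenyl (2S)-2-methylbutanoate | CC[C@H](C)C(=O)Oc1c(OC(C)(C)C)c(OC)c(O)c(C(=O)/C=C/c2ccccc2)c1OC | intermediate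
18 | 2,4-dihydroxy-3,6-dimethoxy-5-[(E)-3-phenylprop-2-enoyl]phenyl (2S)-2-methylbutanoate | CC[C@H](C)C(=O)Oc1c(O)c(OC)c(O)c(C(=O)/C=C/c2ccccc2)c1OC | target

**Step count**
Total: 8 steps. Longest linear sequence: 7 steps (1 → 18 through steps 1, 2, 4, 5, 6, 7 and 8); step 3 is a one-step side branch.

**Steps most likely to fail**

Step 6 (photoacylation). The excited state of the electron-rich trialkoxyquinone may abstract the formyl hydrogen too slowly. Other possible failures are intramolecular hydrogen abstraction from a methoxy group, combination of the radical pair at oxygen instead of carbon, and sensitised isomerisation or [2+2] addition at the styryl double bond. The fallback sets out from 13 and returns at 15, and brings in the acyl group by directed ortho-metalation instead of by a radical. Aqueous sodium dithionite should reduce 13 to 3-tert-butoxy-2,5-dimethoxybenzene-1,4-diol F1. Ethyl vinyl ether with catalytic PPTS then protects both phenols as 3-tert-butoxy-1,4-bis(1-ethoxyethoxy)-2,5-dimethoxybenzene F2 (mixture of acetal diastereomers). n-BuLi/TMEDA in THF at 0 °C removes the only ring hydrogen, which lies between an acetal oxygen and a methoxy group, and the aryllithium adds 1,2 to trans-cinnamaldehyde 14 to give (E)-1-[4-tert-butoxy-2,5-bis(1-ethoxyethoxy)-3,6-dimethoxyphenyl]-3-phenylprop-2-en-1-ol F3. MnO2 oxidises this allylic, benzylic alcohol to (E)-1-[4-tert-butoxy-2,5-bis(1-ethoxyethoxy)-3,6-dimethoxyphenyl]-3-phenylprop-2-en-1-one F4. PPTS in methanol at room temperature removes both acetals but not the aryl tert-butyl ether, which gives 15.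

Step 4 (acetylide addition). Discrimination between the two squarate carbonyls may be poor, so that attack beside the tert-butoxy-bearing carbon leads on to the quinone with methyl and tert-butyl interchanged. The fallback sets out from 8 and returns at 13, and creates the unsymmetrical oxygen pattern after the ring closure instead of before it. Lithium methoxyacetylide 9 made from 8 is added to di-tert-butyl squarate (3,4-di-tert-butoxycyclobut-3-ene-1,2-dione) F5, obtained from squaric acid by the silver-salt alkylation of step 2; its two carbonyls are equivalent. The adduct (±)-2,3-di-tert-butoxy-4-hydroxy-4-(methoxyethynyl)cyclobut-2-en-1-one F6 is heated as in step 5 to give 2,3-di-tert-butoxy-5-methoxy-1,4-benzoquinone F7. One equivalent of sodium methoxide in methanol/THF at low temperature should then exchange one tert-butoxy group by conjugate addition–elimination (vinylogous transesterification), preferentially at C3'. That carbon is β to the C5' carbonyl, the more electron-poor of the two, since the C2' carbonyl already receives electron density from the alkoxy groups at C4' and C6'. Exchange there also relieves the crowding between the neighbouring tert-butoxy groups, and exchange at C6' is degenerate, so the product is 13.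

Step 2 (O-tert-butylation). The tert-butyl cation may be lost as isobutene faster than the weakly nucleophilic squarate oxygen captures it, or alkylation may occur at a carbonyl oxygen. The fallback sets out from 3 and returns at 5, and forms the C–O bond at the ring carbon instead of at the tert-butyl carbon. Oxalyl chloride with catalytic DMF converts 3 into the vinylogous acid chloride 3-chloro-4-methoxycyclobut-3-ene-1,2-dione F8. tert-Butanol and 2,6-lutidine in CH2Cl2 at 0 °C should then give 5 by addition–elimination.

**Further compounds**
F1 | step 6 | 3-tert-butoxy-2,5-dimethoxybenzene-1,4-diol | Oc1cc(OC)c(O)c(OC(C)(C)C)c1OC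
F2 | step 6 | 3-tert-butoxy-1,4-bis(1-ethoxyethoxy)-2,5-dimethoxybenzene | CCOC(C)Oc1cc(OC)c(OC(C)OCC)c(OC(C)(C)C)c1OC
F3 | step 6 | (E)-1-[4-tert-butoxy-2,5-bis(1-ethoxyethoxy)-3,6-dimethoxyphenyl]-3-phenylprop-2-en-1-ol | OC(/C=C/c1ccccc1)c1c(OC(C)OCC)c(OC)c(OC(C)(C)C)c(OC(C)OCC)c1OC
F4 | step 6 | (E)-1-[4-tert-butoxy-2,5-bis(1-ethoxyethoxy)-3,6-dimethoxyphenyl]-3-phenylprop-2-en-1-one | O=C(/C=C/c1ccccc1)c1c(OC(C)OCC)c(OC)c(OC(C)(C)C)c(OC(C)OCC)c1OC
F5 | step 4 | di-tert-butyl squarate (3,4-di-tert-butoxycyclobut-3-ene-1,2-dione) | CC(C)(C)OC1=C(OC(C)(C)C)C(=O)C1=O
F6 | step 4 | (±)-2,3-di-tert-butoxy-4-hydroxy-4-(methoxyethynyl)cyclobut-2-en-1-one | O=C1C(OC(C)(C)C)=C(OC(C)(C)C)C1(O)C#COC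
F7 | step 4 | 2,3-di-tert-butoxy-5-methoxy-1,4-benzoquinone | COC1=CC(=O)C(OC(C)(C)C)=C(OC(C)(C)C)C1=O
F8 | step 2 | 3-chloro-4-methoxycyclobut-3-ene-1,2-dione | COC1=C(Cl)C(=O)C1=O
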